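**Retrosynthetic overview**
1. Target 36 ← DMDO epoxidation of the (Z)-C12=C13 alkene of 16-membered macrolactone 35 (oxirane formed last).
2. 35 ← Yamaguchi macrolactonization (O15–C1) of seco acid 32 (macrolactone formed first; the thiazole ring is bought).
3. 32 ← intermolecular titanium syn-aldol forming C6–C7 between ethyl ketone 10 (C1–C6, fragment A) and aldehyde 27 (C7–C17, fragment B).
4. 10 ← methyl acetoacetate (Noyori hydrogenation sets C3, Fráter–Seebach methylation sets C4); 27 ← B-alkyl Suzuki coupling (C11–C12) of (Z)-vinyl iodide 23 with alkene 14.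
5. 23 ← thiazole ester 15 (Wittig, Brown allylation for C15, iodo-Wittig); 14 ← Evans allylation (C8).

Assumption: positions are quoted in epothilone numbering (C1 = lactone carbonyl, C15 = lactone CH–O, C16=C17 = side-chain alkene), and ionic or chelated adducts that are merely quenched within their own step (alkali-metal enolates, tetrahedral magnesium or aluminium adducts, oxaphosphetanes) are not numbered.

**Fragment A (C1–C6)**

Step 1
Reactants: 1 methyl acetoacetate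
Product: 2 methyl 5-(benzyloxy)-3-oxopentanoate
Conditions: NaH, THF, 0 °C; n-BuLi, 0 °C; BnOCH2Cl, −78 → 0 °C; aq. NH4Cl
Reagents that add atoms: benzyl chloromethyl ether, ClCOCc1ccccc1
Why: Weiler dianion alkylation, in which the terminal carbanion of the acetoacetate dianion is the most nucleophilic site and is alkylated cleanly by the reactive chloromethyl ether.

Step 2
Reactants: 2 methyl 5-(benzyloxy)-3-oxopentanoate
Product: 3 methyl (3S)-5-(benzyloxy)-3-hydroxypentanoate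
Conditions: RuCl2[(S)-BINAP] (0.2 mol %), H2 (10 atm), MeOH, 50 °C
Reagents that add atoms: none
Why: Noyori asymmetric hydrogenation of a β-keto ester, where the (S)-BINAP–ruthenium catalyst gives the 3S alcohol (same sense as methyl acetoacetate to (S)-3-hydroxybutanoate, ≥97% ee) and leaves the benzyl ether untouched; this sets C3.

Step 3
Reactants: 3 methyl (3S)-5-(benzyloxy)-3-hydroxypentanoate
Product: 4 methyl (2S,3S)-5-(benzyloxy)-3-hydroxy-2-methylpentanoate
Conditions: LiN(i-Pr)2 (2.2 equiv), THF, −78 → −20 °C; MeI, HMPA, −78 → 0 °C; aq. NH4Cl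
Reagents that add atoms: iodomethane, CI
Why: Fráter–Seebach alkylation, in which the chelated dilithio alkoxide–enolate is methylated anti to the C3 side chain to give the 2,3-anti ester (dr about 95:5); this sets the C4 methyl stereocenter.

Step 4
Reactants: 4 methyl (2S,3S)-5-(benzyloxy)-3-hydroxy-2-methylpentanoate
Product: 5 (2S,3S)-5-(benzyloxy)-3-hydroxy-N-methoxy-N,2-dimethylpentanamide
Conditions: MeNH(OMe)·HCl, i-PrMgCl, THF, −20 → 0 °C
Reagents that add atoms: N,O-dimethylhydroxylamine hydrochloride, CNOC.Cl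
Why: Weinreb amide formation by aminolysis of the ester with the magnesium amide, which proceeds at low temperature on the magnesium alkoxide without epimerizing the α-center.

Step 5
Reactants: 5 (2S,3S)-5-(benzyloxy)-3-hydroxy-N-methoxy-N,2-dimethylpentanamide
Product: 6 (2S,3S)-5-(benzyloxy)-3-[(tert-butyldimethylsilyl)oxy]-N-methoxy-N,2-dimethylpentanamide
Conditions: TBSOTf, 2,6-lutidine, CH2Cl2, −78 → 0 °C
Reagents that add atoms: tert-butyldimethylsilyl trifluoromethanesulfonate, CC(C)(C)[Si](C)(C)OS(=O)(=O)C(F)(F)F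
Why: Silyl ether formation with the reactive silyl triflate and a non-nucleophilic base protects the hindered secondary alcohol without touching the amide.

Step 6
Reactants: 6 (2S,3S)-5-(benzyloxy)-3-[(tert-butyldimethylsilyl)oxy]-N-methoxy-N,2-dimethylpentanamide
Product: 7 (4S,5S)-7-(benzyloxy)-5-[(tert-butyldimethylsilyl)oxy]-4-methylheptan-3-one
Conditions: EtMgBr, THF, 0 °C; aq. NH4Cl
Reagents that add atoms: ethylmagnesium bromide, CC[Mg]Br
Why: Weinreb ketone synthesis, where the chelated tetrahedral adduct survives until work-up, so there is no over-addition and no enolization of the α-stereocenter.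

Step 7
Reactants: 7 (4S,5S)-7-(benzyloxy)-5-[(tert-butyldimethylsilyl)oxy]-4-methylheptan-3-one
Product: 8 (4S,5S)-5-[(tert-butyldimethylsilyl)oxy]-7-hydroxy-4-methylheptan-3-one
Conditions: H2 (1 atm), 10% Pd/C, EtOAc, rt
Reagents that add atoms: none
Why: Catalytic hydrogenolysis of the benzyl ether under neutral conditions leaves the ketone and the silyl ether intact (the product equilibrates with its cyclic hemiketal, which does not matter for the next step).

Step 8
Reactants: 8 (4S,5S)-5-[(tert-butyldimethylsilyl)oxy]-7-hydroxy-4-methylheptan-3-one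
Product: 9 (3S,4S)-3-[(tert-butyldimethylsilyl)oxy]-4-methyl-5-oxoheptanoic acid
Conditions: TEMPO (20 mol %), PhI(OAc)2 (2.2 equiv), MeCN/H2O 1:1, rt
Reagents that add atoms: water, O
Why: Oxoammonium (TEMPO) oxidation of the primary alcohol through the aldehyde hydrate to the acid at near-neutral pH, which avoids epimerization at C4 and β-elimination of the silyloxy group.

Step 9
Reactants: 9 (3S,4S)-3-[(tert-butyldimethylsilyl)oxy]-4-methyl-5-oxoheptanoic acid
Product: 10 2,2,2-trichloroethyl (3S,4S)-3-[(tert-butyldimethylsilyl)oxy]-4-methyl-5-oxoheptanoate (fragment A)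
Conditions: Cl3CCH2OH (3 equiv), EDC·HCl, DMAP (5 mol %), CH2Cl2, 0 °C → rt
Reagents that add atoms: 2,2,2-trichloroethanol, OCC(Cl)(Cl)Cl
Why: Steglich esterification installs an ester that tolerates Lewis acids, silyl triflates, boranes and fluoride and is later removed reductively under non-basic conditions.

**Fragment B (C7–C17)**

Step 10
Reactants: 11 (4R)-4-benzyl-3-propanoyl-1,3-oxazolidin-2-one
Product: 12 (4R)-4-benzyl-3-[(2S)-2-methylpent-4-enoyl]-1,3-oxazolidin-2-one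
Conditions: NaN(SiMe3)2, THF, −78 °C; allyl iodide, −78 → −45 °C
Reagents that add atoms: allyl iodide, C=CCI
Why: Evans asymmetric alkylation, in which the chelated Z-sodium enolate is allylated on the face opposite the benzyl group (dr ≥ 97:3); this sets the C8 methyl stereocenter as S.

Step 11
Reactants: 12 (4R)-4-benzyl-3-[(2S)-2-methylpent-4-enoyl]-1,3-oxazolidin-2-one
Product: 13 (2S)-2-methylpent-4-en-1-ol
Conditions: LiBH4, MeOH (1 equiv), Et2O, 0 °C
Reagents that add atoms: none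
Why: Reductive removal of the auxiliary by hydride attack on the exocyclic imide carbonyl gives the primary alcohol without epimerization and returns the oxazolidinone.

Step 12
Reactants: 13 (2S)-2-methylpent-4-en-1-ol
Product: 14 (2S)-2-methylpent-4-en-1-yl 2,2-dimethylpropanoate
Conditions: PivCl, pyridine, DMAP (cat.), CH2Cl2, 0 °C → rt
Reagents that add atoms: pivaloyl chloride, CC(C)(C)C(=O)Cl
Why: Acylation gives a pivalate that survives hydroboration and aqueous carbonate and can later be removed by hydride in the presence of a triethylsilyl ether.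

Step 13
Reactants: 15 ethyl 2-methyl-1,3-thiazole-4-carboxylate
Product: 16 2-methyl-1,3-thiazole-4-carbaldehyde
Conditions: i-Bu2AlH (1.1 equiv), CH2Cl2, −78 °C; MeOH, aq. KNaC4H4O6
Reagents that add atoms: none
Why: Partial ester reduction, where the aluminium hemiacetal is stable at −78 °C and releases the aldehyde only on work-up.

Step 14
Reactants: 16 2-methyl-1,3-thiazole-4-carbaldehyde
Product: 17 (2E)-2-methyl-3-(2-methyl-1,3-thiazol-4-yl)prop-2-enal
Conditions: Ph3P=C(CH3)CHO, toluene, 90 °C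
Reagents that add atoms: 2-(triphenylphosphoranylidene)propanal, CC(C=O)=P(c1ccccc1)(c1ccccc1)c1ccccc1
Why: Wittig olefination with a stabilized ylide is under thermodynamic control and gives the E-trisubstituted enal (the C16=C17 geometry of the target).

Step 15
Reactants: 17 (2E)-2-methyl-3-(2-methyl-1,3-thiazol-4-yl)prop-2-enal
Product: 19 (1E,3S)-2-methyl-1-(2-methyl-1,3-thiazol-4-yl)hexa-1,5-dien-3-ol, via diisopinocampheylborinate ester 18 (not isolated)
Conditions: (−)-Ipc2BOMe, CH2=CHCH2MgBr, Et2O, 0 °C → rt (Mg salts filtered off); 17, −100 °C; then NaOH, H2O2, 0 °C → rt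
Reagents that add atoms: allylmagnesium bromide, C=CC[Mg]Br
Why: Brown asymmetric allylboration through a chair transition state, in which the allylborane derived from (+)-α-pinene adds to the Si face of the aldehyde (≥95% ee); this sets C15 as S.

Step 16
Reactants: 19 (1E,3S)-2-methyl-1-(2-methyl-1,3-thiazol-4-yl)hexa-1,5-dien-3-ol
Product: 20 4-[(1E,3S)-2-methyl-3-(triethylsilyloxy)hexa-1,5-dien-1-yl]-2-methyl-1,3-thiazole
Conditions: Et3SiCl, imidazole, DMF, 0 °C
Reagents that add atoms: chlorotriethylsilane, CC[Si](Cl)(CC)CC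
Why: Silylation gives a triethylsilyl ether that can later be removed selectively in the presence of the two tert-butyldimethylsilyl ethers.

Step 17
Reactants: 20 4-[(1E,3S)-2-methyl-3-(triethylsilyloxy)hexa-1,5-dien-1-yl]-2-methyl-1,3-thiazole
Product: 22 (3S,4E)-4-methyl-5-(2-methyl-1,3-thiazol-4-yl)-3-(triethylsilyloxy)pent-4-enal, via terminal 1,2-diol 21 (not isolated)
Conditions: OsO4 (2 mol %), NMO, acetone/H2O, 0 °C; then NaIO4, THF/pH 7 buffer, rt
Reagents that add atoms: 4-methylmorpholine N-oxide, C[N+]1([O-])CCOCC1; water, O (both deliver oxygen through the OsO4 they regenerate)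
Why: Upjohn dihydroxylation followed by periodate glycol cleavage (Lemieux–Johnson sequence) is selective for the unhindered monosubstituted alkene over the hindered, thiazole-conjugated trisubstituted one.

Step 18
Reactants: 22 (3S,4E)-4-methyl-5-(2-methyl-1,3-thiazol-4-yl)-3-(triethylsilyloxy)pent-4-enal
Product: 23 4-[(1E,3S,5Z)-6-iodo-2-methyl-3-(triethylsilyloxy)hepta-1,5-dien-1-yl]-2-methyl-1,3-thiazole
Conditions: [Ph3PEt]I, n-BuLi, THF, rt; I2, −78 °C; NaN(SiMe3)2, −20 °C; then 22, −78 → −20 °C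
Reagents that add atoms: ethyltriphenylphosphonium iodide, CC[P+](c1ccccc1)(c1ccccc1)c1ccccc1.[I-]; iodine, II
Why: Stork–Zhao-type Wittig olefination with the α-iodo ylide is kinetically Z-selective, placing iodine cis to the chain so that the later coupling gives the (Z)-C12=C13 alkene.

Step 19
Reactants: 14 (2S)-2-methylpent-4-en-1-yl 2,2-dimethylpropanoate; 23 4-[(1E,3S,5Z)-6-iodo-2-methyl-3-(triethylsilyloxy)hepta-1,5-dien-1-yl]-2-methyl-1,3-thiazole
Product: 25 (2S,6Z,9S,10E)-2,6,10-trimethyl-11-(2-methyl-1,3-thiazol-4-yl)-9-(triethylsilyloxy)undeca-6,10-dien-1-yl 2,2-dimethylpropanoate, via B-alkyl-9-BBN adduct 24 (not isolated)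
Conditions: 14, 9-BBN-H, THF, rt; then 23, PdCl2(dppf) (10 mol %), Ph3As, Cs2CO3, DMF/H2O, rt
Reagents that add atoms: none
Why: Anti-Markovnikov hydroboration followed by B-alkyl Suzuki–Miyaura coupling forms C11–C12 with retention of the vinyl iodide geometry, and the hindered trisubstituted alkenes and the thiazole are tolerated.

Step 20
Reactants: 25 (2S,6Z,9S,10E)-2,6,10-trimethyl-11-(2-methyl-1,3-thiazol-4-yl)-9-(triethylsilyloxy)undeca-6,10-dien-1-yl 2,2-dimethylpropanoate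
Product: 26 (2S,6Z,9S,10E)-2,6,10-trimethyl-11-(2-methyl-1,3-thiazol-4-yl)-9-(triethylsilyloxy)undeca-6,10-dien-1-ol
Conditions: i-Bu2AlH (3 equiv), CH2Cl2, −78 °C; aq. KNaC4H4O6
Reagents that add atoms: none
Why: Reductive cleavage of the pivalate by hydride frees the primary alcohol under non-acidic, non-fluoride conditions, so the triethylsilyl ether stays.

Step 21
Reactants: 26 (2S,6Z,9S,10E)-2,6,10-trimethyl-11-(2-methyl-1,3-thiazol-4-yl)-9-(triethylsilyloxy)undeca-6,10-dien-1-ol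
Product: 27 (2S,6Z,9S,10E)-2,6,10-trimethyl-11-(2-methyl-1,3-thiazol-4-yl)-9-(triethylsilyloxy)undeca-6,10-dienal (fragment B)
Conditions: Dess–Martin periodinane, NaHCO3, CH2Cl2, 0 °C → rt; used at once
Reagents that add atoms: none
Why: Dess–Martin oxidation under buffered, non-basic conditions gives the α-methyl aldehyde without epimerizing C8.

**Fragment union and endgame**

Step 22
Reactants: 10 2,2,2-trichloroethyl (3S,4S)-3-[(tert-butyldimethylsilyl)oxy]-4-methyl-5-oxoheptanoate; 27 (2S,6Z,9S,10E)-2,6,10-trimethyl-11-(2-methyl-1,3-thiazol-4-yl)-9-(triethylsilyloxy)undeca-6,10-dienal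
Product: 29 2,2,2-trichloroethyl (3S,4S,6R,7S,8S,12Z,15S,16E)-3-[(tert-butyldimethylsilyl)oxy]-7-hydroxy-4,6,8,12,16-pentamethyl-17-(2-methyl-1,3-thiazol-4-yl)-5-oxo-15-(triethylsilyloxy)heptadeca-12,16-dienoate, via trichlorotitanium Z-enolate 28 (not isolated)
Conditions: 10 (1.6 equiv), TiCl4 (1.7 equiv), i-Pr2NEt (1.9 equiv), CH2Cl2, −78 °C, 1 h; then 27 (1.0 equiv), −78 °C; pH 7 buffer
Reagents that add atoms: none
Why: Chlorotitanium-enolate aldol through a closed Zimmerman–Traxler transition state, in which soft enolization at the less hindered ethyl CH2 gives the Z-enolate (6,7-syn), the C4 stereocenter directs attack so that the C4 and C6 methyls end up syn (6R), and the Z-enolate's anti-Felkin preference toward the (S)-α-methyl aldehyde gives 7,8-anti (7S), so the control elements are matched.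

Step 23
Reactants: 29 2,2,2-trichloroethyl (3S,4S,6R,7S,8S,12Z,15S,16E)-3-[(tert-butyldimethylsilyl)oxy]-7-hydroxy-4,6,8,12,16-pentamethyl-17-(2-methyl-1,3-thiazol-4-yl)-5-oxo-15-(triethylsilyloxy)heptadeca-12,16-dienoate
Product: 30 2,2,2-trichloroethyl (3S,4S,6R,7S,8S,12Z,15S,16E)-3,7-bis[(tert-butyldimethylsilyl)oxy]-4,6,8,12,16-pentamethyl-17-(2-methyl-1,3-thiazol-4-yl)-5-oxo-15-(triethylsilyloxy)heptadeca-12,16-dienoate
Conditions: TBSOTf, 2,6-lutidine, CH2Cl2, −78 → 0 °C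
Reagents that add atoms: tert-butyldimethylsilyl trifluoromethanesulfonate, CC(C)(C)[Si](C)(C)OS(=O)(=O)C(F)(F)F
Why: Silyl triflate silylation caps the hindered C7 aldol hydroxyl at low temperature, which blocks retro-aldol cleavage in later steps while the hindered ketone is not enolized by 2,6-lutidine.

Step 24
Reactants: 30 2,2,2-trichloroethyl (3S,4S,6R,7S,8S,12Z,15S,16E)-3,7-bis[(tert-butyldimethylsilyl)oxy]-4,6,8,12,16-pentamethyl-17-(2-methyl-1,3-thiazol-4-yl)-5-oxo-15-(triethylsilyloxy)heptadeca-12,16-dienoate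
Product: 31 2,2,2-trichloroethyl (3S,4S,6R,7S,8S,12Z,15S,16E)-3,7-bis[(tert-butyldimethylsilyl)oxy]-15-hydroxy-4,6,8,12,16-pentamethyl-17-(2-methyl-1,3-thiazol-4-yl)-5-oxoheptadeca-12,16-dienoate
Conditions: HF·pyridine, pyridine, THF, 0 °C
Reagents that add atoms: none
Why: Selective desilylation, since buffered HF cleaves the triethylsilyl ether far faster than the two hindered tert-butyldimethylsilyl ethers and is not basic, so C4, C6 and the β-silyloxy ketone are safe.

Step 25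
Reactants: 31 2,2,2-trichloroethyl (3S,4S,6R,7S,8S,12Z,15S,16E)-3,7-bis[(tert-butyldimethylsilyl)oxy]-15-hydroxy-4,6,8,12,16-pentamethyl-17-(2-methyl-1,3-thiazol-4-yl)-5-oxoheptadeca-12,16-dienoate
Product: 32 (3S,4S,6R,7S,8S,12Z,15S,16E)-3,7-bis[(tert-butyldimethylsilyl)oxy]-15-hydroxy-4,6,8,12,16-pentamethyl-17-(2-methyl-1,3-thiazol-4-yl)-5-oxoheptadeca-12,16-dienoic acid
Conditions: Zn, AcOH/THF 1:4, rt
Reagents that add atoms: none
Why: Reductive fragmentation of the trichloroethyl ester by zinc (two-electron reduction and β-elimination) frees the acid without base, fluoride or hydrogenation.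

Step 26
Reactants: 32 (3S,4S,6R,7S,8S,12Z,15S,16E)-3,7-bis[(tert-butyldimethylsilyl)oxy]-15-hydroxy-4,6,8,12,16-pentamethyl-17-(2-methyl-1,3-thiazol-4-yl)-5-oxoheptadeca-12,16-dienoic acid
Product: 34 (4S,5S,7R,8S,9S,13Z,16S)-4,8-bis[(tert-butyldimethylsilyl)oxy]-5,7,9,13-tetramethyl-16-[(1E)-1-(2-methyl-1,3-thiazol-4-yl)prop-1-en-2-yl]-1-oxacyclohexadec-13-ene-2,6-dione, via mixed trichlorobenzoic anhydride 33 (not isolated)
Conditions: 2,4,6-Cl3C6H2COCl, Et3N, THF, 0 °C → rt; then slow addition to DMAP, toluene (0.002 M), rt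
Reagents that add atoms: none
Why: Yamaguchi macrolactonization, in which the mixed anhydride is attacked by DMAP and the acylpyridinium is trapped by the C15 hydroxyl at high dilution with retention at C15; the Z-alkene pre-organizes the 16-membered ring.

Step 27
Reactants: 34 (4S,5S,7R,8S,9S,13Z,16S)-4,8-bis[(tert-butyldimethylsilyl)oxy]-5,7,9,13-tetramethyl-16-[(1E)-1-(2-methyl-1,3-thiazol-4-yl)prop-1-en-2-yl]-1-oxacyclohexadec-13-ene-2,6-dione
Product: 35 (4S,5S,7R,8S,9S,13Z,16S)-4,8-dihydroxy-5,7,9,13-tetramethyl-16-[(1E)-1-(2-methyl-1,3-thiazol-4-yl)prop-1-en-2-yl]-1-oxacyclohexadec-13-ene-2,6-dione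
Conditions: HF·pyridine, THF, 0 °C → rt
Reagents that add atoms: none
Why: Global fluoride-mediated desilylation under mildly acidic conditions avoids retro-aldol cleavage and epimerization of the two β-hydroxy ketone units.

Step 28
Reactants: 35 (4S,5S,7R,8S,9S,13Z,16S)-4,8-dihydroxy-5,7,9,13-tetramethyl-16-[(1E)-1-(2-methyl-1,3-thiazol-4-yl)prop-1-en-2-yl]-1-oxacyclohexadec-13-ene-2,6-dione
Product: 36 (1S,3S,7S,8S,10R,11S,12S,16R)-7,11-dihydroxy-8,10,12,16-tetramethyl-3-[(1E)-1-(2-methyl-1,3-thiazol-4-yl)prop-1-en-2-yl]-4,17-dioxabicyclo[14.1.0]heptadecane-5,9-dione (target; 3S,4S,6R,7S,8S,12R,13S,15S in epothilone numbering)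
Conditions: DMDO (acetone solution), CH2Cl2, −50 °C
Reagents that add atoms: dimethyldioxirane, CC1(C)OO1
Why: Electrophilic dioxirane epoxidation is stereospecific (cis) and attacks the more electron-rich, unconjugated C12=C13 alkene from the exposed face of the macrolactone, as in the parent 12,13-desoxy series, giving the (12R,13S) oxirane.

**Compound list**
1 | methyl acetoacetate | CC(=O)CC(=O)OC | starting material
2 | methyl 5-(benzyloxy)-3-oxopentanoate | COC(=O)CC(=O)CCOCc1ccccc1 | intermediate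
3 | methyl (3S)-5-(benzyloxy)-3-hydroxypentanoate | COC(=O)C[C@@H](O)CCOCc1ccccc1 | intermediate
4 | methyl (2S,3S)-5-(benzyloxy)-3-hydroxy-2-methylpentanoate (2,3-anti) | COC(=O)[C@@H](C)[C@@H](O)CCOCc1ccccc1 | intermediate
5 | (2S,3S)-5-(benzyloxy)-3-hydroxy-N-methoxy-N,2-dimethylpentanamide | CON(C)C(=O)[C@@H](C)[C@@H](O)CCOCc1ccccc1 | intermediate
6 | (2S,3S)-5-(benzyloxy)-3-[(tert-butyldimethylsilyl)oxy]-N-methoxy-N,2-dimethylpentanamide | CON(C)C(=O)[C@@H](C)[C@@H](O[Si](C)(C)C(C)(C)C)CCOCc1ccccc1 | intermediate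
7 | (4S,5S)-7-(benzyloxy)-5-[(tert-butyldimethylsilyl)oxy]-4-methylheptan-3-one | CCC(=O)[C@@H](C)[C@@H](O[Si](C)(C)C(C)(C)C)CCOCc1ccccc1 | intermediate
8 | (4S,5S)-5-[(tert-butyldimethylsilyl)oxy]-7-hydroxy-4-methylheptan-3-one | CCC(=O)[C@@H](C)[C@@H](O[Si](C)(C)C(C)(C)C)CCO | intermediate
9 | (3S,4S)-3-[(tert-butyldimethylsilyl)oxy]-4-methyl-5-oxoheptanoic acid | CCC(=O)[C@@H](C)[C@@H](O[Si](C)(C)C(C)(C)C)CC(=O)O | intermediate
10 | 2,2,2-trichloroethyl (3S,4S)-3-[(tert-butyldimethylsilyl)oxy]-4-methyl-5-oxoheptanoate (fragment A) | CCC(=O)[C@@H](C)[C@@H](O[Si](C)(C)C(C)(C)C)CC(=O)OCC(Cl)(Cl)Cl | intermediate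
11 | (4R)-4-benzyl-3-propanoyl-1,3-oxazolidin-2-one | CCC(=O)N1[C@H](Cc2ccccc2)COC1=O | starting material
12 | (4R)-4-benzyl-3-[(2S)-2-methylpent-4-enoyl]-1,3-oxazolidin-2-one | C=CC[C@H](C)C(=O)N1[C@H](Cc2ccccc2)COC1=O | intermediate
13 | (2S)-2-methylpent-4-en-1-ol | C=CC[C@H](C)CO | intermediate
14 | (2S)-2-methylpent-4-en-1-yl 2,2-dimethylpropanoate | C=CC[C@H](C)COC(=O)C(C)(C)C | intermediate
15 | ethyl 2-methyl-1,3-thiazole-4-carboxylate | CCOC(=O)c1csc(C)n1 | starting material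
16 | 2-methyl-1,3-thiazole-4-carbaldehyde | O=Cc1csc(C)n1 | intermediate
17 | (2E)-2-methyl-3-(2-methyl-1,3-thiazol-4-yl)prop-2-enal | C/C(C=O)=C\c1csc(C)n1 | intermediate
18 | (1E,3S)-2-methyl-1-(2-methyl-1,3-thiazol-4-yl)hexa-1,5-dien-3-yl diisopinocampheylborinate | C/C(=C\c1csc(C)n1)[C@@H](OB([C@H]2[C@H](C)[C@H]3C[C@@H](C2)C3(C)C)[C@H]2[C@H](C)[C@H]3C[C@@H](C2)C3(C)C)CC=C | intermediate (not isolated)
19 | (1E,3S)-2-methyl-1-(2-methyl-1,3-thiazol-4-yl)hexa-1,5-dien-3-ol | C/C(=C\c1csc(C)n1)[C@@H](O)CC=C | intermediate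
20 | 4-[(1E,3S)-2-methyl-3-(triethylsilyloxy)hexa-1,5-dien-1-yl]-2-methyl-1,3-thiazole | C/C(=C\c1csc(C)n1)[C@@H](O[Si](CC)(CC)CC)CC=C | intermediate
21 | (4S,5E)-5-methyl-6-(2-methyl-1,3-thiazol-4-yl)-4-(triethylsilyloxy)hex-5-ene-1,2-diol (both C2 epimers) | C/C(=C\c1csc(C)n1)[C@@H](O[Si](CC)(CC)CC)CC(O)CO | intermediate (not isolated)
22 | (3S,4E)-4-methyl-5-(2-methyl-1,3-thiazol-4-yl)-3-(triethylsilyloxy)pent-4-enal | C/C(=C\c1csc(C)n1)[C@@H](O[Si](CC)(CC)CC)CC=O | intermediate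
23 | 4-[(1E,3S,5Z)-6-iodo-2-methyl-3-(triethylsilyloxy)hepta-1,5-dien-1-yl]-2-methyl-1,3-thiazole | C/C(=C\c1csc(C)n1)[C@@H](O[Si](CC)(CC)CC)C/C=C(/C)I | intermediate
24 | (2S)-5-(9-borabicyclo[3.3.1]nonan-9-yl)-2-methylpentyl 2,2-dimethylpropanoate | CC(C)(C)C(=O)OC[C@@H](C)CCCB1C2CCCC1CCC2 | intermediate (not isolated)
25 | (2S,6Z,9S,10E)-2,6,10-trimethyl-11-(2-methyl-1,3-thiazol-4-yl)-9-(triethylsilyloxy)undeca-6,10-dien-1-yl 2,2-dimethylpropanoate | C/C(=C\c1csc(C)n1)[C@@H](O[Si](CC)(CC)CC)C/C=C(/C)CCC[C@H](C)COC(=O)C(C)(C)C | intermediate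
26 | (2S,6Z,9S,10E)-2,6,10-trimethyl-11-(2-methyl-1,3-thiazol-4-yl)-9-(triethylsilyloxy)undeca-6,10-dien-1-ol | C/C(=C\c1csc(C)n1)[C@@H](O[Si](CC)(CC)CC)C/C=C(/C)CCC[C@H](C)CO | intermediate
27 | (2S,6Z,9S,10E)-2,6,10-trimethyl-11-(2-methyl-1,3-thiazol-4-yl)-9-(triethylsilyloxy)undeca-6,10-dienal (fragment B) | C/C(=C\c1csc(C)n1)[C@@H](O[Si](CC)(CC)CC)C/C=C(/C)CCC[C@H](C)C=O | intermediate
28 | 2,2,2-trichloroethyl (3S,4S,5Z)-3-[(tert-butyldimethylsilyl)oxy]-4-methyl-5-[(trichlorotitanio)oxy]hept-5-enoate (tetravalent titanium Z-enolate of 10) | C/C=C(\O[Ti](Cl)(Cl)Cl)[C@@H](C)[C@@H](O[Si](C)(C)C(C)(C)C)CC(=O)OCC(Cl)(Cl)Cl | intermediate (not isolated)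
29 | 2,2,2-trichloroethyl (3S,4S,6R,7S,8S,12Z,15S,16E)-3-[(tert-butyldimethylsilyl)oxy]-7-hydroxy-4,6,8,12,16-pentamethyl-17-(2-methyl-1,3-thiazol-4-yl)-5-oxo-15-(triethylsilyloxy)heptadeca-12,16-dienoate | C/C(=C\c1csc(C)n1)[C@@H](O[Si](CC)(CC)CC)C/C=C(/C)CCC[C@H](C)[C@H](O)[C@@H](C)C(=O)[C@@H](C)[C@@H](O[Si](C)(C)C(C)(C)C)CC(=O)OCC(Cl)(Cl)Cl | intermediate
30 | 2,2,2-trichloroethyl (3S,4S,6R,7S,8S,12Z,15S,16E)-3,7-bis[(tert-butyldimethylsilyl)oxy]-4,6,8,12,16-pentamethyl-17-(2-methyl-1,3-thiazol-4-yl)-5-oxo-15-(triethylsilyloxy)heptadeca-12,16-dienoate | C/C(=C\c1csc(C)n1)[C@@H](O[Si](CC)(CC)CC)C/C=C(/C)CCC[C@H](C)[C@H](O[Si](C)(C)C(C)(C)C)[C@@H](C)C(=O)[C@@H](C)[C@@H](O[Si](C)(C)C(C)(C)C)CC(=O)OCC(Cl)(Cl)Cl | intermediate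
31 | 2,2,2-trichloroethyl (3S,4S,6R,7S,8S,12Z,15S,16E)-3,7-bis[(tert-butyldimethylsilyl)oxy]-15-hydroxy-4,6,8,12,16-pentamethyl-17-(2-methyl-1,3-thiazol-4-yl)-5-oxoheptadeca-12,16-dienoate | C/C(=C\c1csc(C)n1)[C@@H](O)C/C=C(/C)CCC[C@H](C)[C@H](O[Si](C)(C)C(C)(C)C)[C@@H](C)C(=O)[C@@H](C)[C@@H](O[Si](C)(C)C(C)(C)C)CC(=O)OCC(Cl)(Cl)Cl | intermediate
32 | (3S,4S,6R,7S,8S,12Z,15S,16E)-3,7-bis[(tert-butyldimethylsilyl)oxy]-15-hydroxy-4,6,8,12,16-pentamethyl-17-(2-methyl-1,3-thiazol-4-yl)-5-oxoheptadeca-12,16-dienoic acid | C/C(=C\c1csc(C)n1)[C@@H](O)C/C=C(/C)CCC[C@H](C)[C@H](O[Si](C)(C)C(C)(C)C)[C@@H](C)C(=O)[C@@H](C)[C@@H](O[Si](C)(C)C(C)(C)C)CC(=O)O | intermediate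
33 | mixed anhydride of 32 with 2,4,6-trichlorobenzoic acid | C/C(=C\c1csc(C)n1)[C@@H](O)C/C=C(/C)CCC[C@H](C)[C@H](O[Si](C)(C)C(C)(C)C)[C@@H](C)C(=O)[C@@H](C)[C@@H](O[Si](C)(C)C(C)(C)C)CC(=O)OC(=O)c1c(Cl)cc(Cl)cc1Cl | intermediate (not isolated)
34 | (4S,5S,7R,8S,9S,13Z,16S)-4,8-bis[(tert-butyldimethylsilyl)oxy]-5,7,9,13-tetramethyl-16-[(1E)-1-(2-methyl-1,3-thiazol-4-yl)prop-1-en-2-yl]-1-oxacyclohexadec-13-ene-2,6-dione | C/C(=C\c1csc(C)n1)[C@@H]1C/C=C(/C)CCC[C@H](C)[C@H](O[Si](C)(C)C(C)(C)C)[C@@H](C)C(=O)[C@@H](C)[C@@H](O[Si](C)(C)C(C)(C)C)CC(=O)O1 | intermediate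
35 | (4S,5S,7R,8S,9S,13Z,16S)-4,8-dihydroxy-5,7,9,13-tetramethyl-16-[(1E)-1-(2-methyl-1,3-thiazol-4-yl)prop-1-en-2-yl]-1-oxacyclohexadec-13-ene-2,6-dione | C/C(=C\c1csc(C)n1)[C@@H]1C/C=C(/C)CCC[C@H](C)[C@H](O)[C@@H](C)C(=O)[C@@H](C)[C@@H](O)CC(=O)O1 | intermediate
36 | (1S,3S,7S,8S,10R,11S,12S,16R)-7,11-dihydroxy-8,10,12,16-tetramethyl-3-[(1E)-1-(2-methyl-1,3-thiazol-4-yl)prop-1-en-2-yl]-4,17-dioxabicyclo[14.1.0]heptadecane-5,9-dione | C/C(=C\c1csc(C)n1)[C@@H]1C[C@@H]2O[C@]2(C)CCC[C@H](C)[C@H](O)[C@@H](C)C(=O)[C@@H](C)[C@@H](O)CC(=O)O1 | target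

**Totals**
Total steps: 28. Longest linear sequence: 16 steps (steps 13–28 from 15; equally steps 1–9 then 22–28 from 1).

**Three steps most likely to fail, with fallbacks**

Step 22 (the fragment-uniting aldol). The Lewis-basic thiazole and the allylic triethylsilyl ether of 27 may bind or be attacked by the titanium species. The facial selectivity also rests on double stereodifferentiation that has not been tested on exactly this ketone. Fallback: run the same aldol on a small, thiazole-free aldehyde and attach the thiazole half afterwards. It sets out from alcohol 13 and from enolate 28 (made from 10 as in step 22) and returns at 30. Alcohol 13 is oxidised with Dess–Martin periodinane to (2S)-2-methylpent-4-enal F1, which is added as a cold CH2Cl2 solution to 28. This gives 2,2,2-trichloroethyl (3S,4S,6R,7S,8S)-3-[(tert-butyldimethylsilyl)oxy]-7-hydroxy-4,6,8-trimethyl-5-oxoundec-10-enoate F2. TBSOTf and 2,6-lutidine convert it into the 3,7-bis(silyl ether) F3. 9-BBN-H then hydroborates the terminal alkene (the hindered ketone and the ester are left alone) to give the B-alkyl-9-BBN adduct F4. This is coupled with vinyl iodide 23 (PdCl2(dppf), Ph3As, Cs2CO3 or K3PO4, DMF/H2O, rt) to give 30, and the route resumes at step 24.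

Step 18 (Z-iodo-olefination). Yields of this Wittig reaction are typically moderate, and the β-silyloxy aldehyde 22 can eliminate under the basic ylide. Fallback: build the Z-haloalkene in two stereodefined steps. It sets out from 22 and returns at 25. CBr4, PPh3 and Et3N (CH2Cl2, 0 °C) give 4-[(1E,3S)-6,6-dibromo-2-methyl-3-(triethylsilyloxy)hexa-1,5-dien-1-yl]-2-methyl-1,3-thiazole F5. A trans-selective Negishi monomethylation (Me2Zn, PdCl2(DPEphos) cat., THF, 0 °C → rt) replaces only the bromide trans to the chain and gives 4-[(1E,3S,5Z)-6-bromo-2-methyl-3-(triethylsilyloxy)hepta-1,5-dien-1-yl]-2-methyl-1,3-thiazole F6. This is coupled with borane 24 (Pd(t-Bu3P)2, a zerovalent palladium catalyst, K3PO4, THF/H2O, 40 °C) with retention to give 25.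

Step 28 (epoxidation). Face selectivity depends on the conformation of a macrolactone that lacks one of the usual C4 methyl groups, and the second alkene or the thiazole could compete. Fallback: epoxidise under reagent control before deprotection. It sets out from 34 and returns at 36. A Shi epoxidation of 34 uses the L-fructose-derived enantiomer of the Shi ketone (30 mol %), KHSO5 and K2CO3 buffer in MeCN/dimethoxymethane/H2O at 0 °C. Its dioxirane delivers oxygen in the (S,S) sense to the C14–C13=C12–CH3 trans array and so reinforces the substrate bias. The product is (1S,3S,7S,8S,10R,11S,12S,16R)-7,11-bis[(tert-butyldimethylsilyl)oxy]-8,10,12,16-tetramethyl-3-[(1E)-1-(2-methyl-1,3-thiazol-4-yl)prop-1-en-2-yl]-4,17-dioxabicyclo[14.1.0]heptadecane-5,9-dione F7, which HF·pyridine in THF desilylates to 36.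

**Further compounds**
F1 | step 22 | (2S)-2-methylpent-4-enal | C=CC[C@H](C)C=O
F2 | step 22 | 2,2,2-trichloroethyl (3S,4S,6R,7S,8S)-3-[(tert-butyldimethylsilyl)oxy]-7-hydroxy-4,6,8-trimethyl-5-oxoundec-10-enoate | C=CC[C@H](C)[C@H](O)[C@@H](C)C(=O)[C@@H](C)[C@@H](O[Si](C)(C)C(C)(C)C)CC(=O)OCC(Cl)(Cl)Cl
F3 | step 22 | 2,2,2-trichloroethyl (3S,4S,6R,7S,8S)-3,7-bis[(tert-butyldimethylsilyl)oxy]-4,6,8-trimethyl-5-oxoundec-10-enoate | C=CC[C@H](C)[C@H](O[Si](C)(C)C(C)(C)C)[C@@H](C)C(=O)[C@@H](C)[C@@H](O[Si](C)(C)C(C)(C)C)CC(=O)OCC(Cl)(Cl)Cl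
F4 | step 22 | 2,2,2-trichloroethyl (3S,4S,6R,7S,8S)-11-(9-borabicyclo[3.3.1]nonan-9-yl)-3,7-bis[(tert-butyldimethylsilyl)oxy]-4,6,8-trimethyl-5-oxoundecanoate | C1CCC2CCCC1B2CCC[C@H](C)[C@H](O[Si](C)(C)C(C)(C)C)[C@@H](C)C(=O)[C@@H](C)[C@@H](O[Si](C)(C)C(C)(C)C)CC(=O)OCC(Cl)(Cl)Cl
F5 | step 18 | 4-[(1E,3S)-6,6-dibromo-2-methyl-3-(triethylsilyloxy)hexa-1,5-dien-1-yl]-2-methyl-1,3-thiazole | C/C(=C\c1csc(C)n1)[C@@H](O[Si](CC)(CC)CC)CC=C(Br)Br
F6 | step 18 | 4-[(1E,3S,5Z)-6-bromo-2-methyl-3-(triethylsilyloxy)hepta-1,5-dien-1-yl]-2-methyl-1,3-thiazole | C/C(=C\c1csc(C)n1)[C@@H](O[Si](CC)(CC)CC)C/C=C(/C)Br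
F7 | step 28 | (1S,3S,7S,8S,10R,11S,12S,16R)-7,11-bis[(tert-butyldimethylsilyl)oxy]-8,10,12,16-tetramethyl-3-[(1E)-1-(2-methyl-1,3-thiazol-4-yl)prop-1-en-2-yl]-4,17-dioxabicyclo[14.1.0]heptadecane-5,9-dione | C/C(=C\c1csc(C)n1)[C@@H]1C[C@@H]2O[C@]2(C)CCC[C@H](C)[C@H](O[Si](C)(C)C(C)(C)C)[C@@H](C)C(=O)[C@@H](C)[C@@H](O[Si](C)(C)C(C)(C)C)CC(=O)O1
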